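Which flask, grey or red, puts the larger share into monomer in chains when monomer in chains and side product are counted together?

| flask | free monomer | transfer agent | initiator | impurity | temperature | remark | time |
|---|---|---|---|---|---|---|---|
| alder | 0.37 M | 0.0111 M | 7.4 mM | 0.55 mM | 45 °C | run made earlier |  |
| oak | 0.37 M | 0.0111 M | 7.4 mM | 0.83 mM | 60 °C | run made earlier |  |
| cedar | 0.37 M | 0.0056 M | 7.4 mM | 1.1 mM | 45 °C | run made earlier |  |
| grey | 0.37 M | 0.0111 M | 7.4 mM | 1.1 mM | 50 °C |  | 8.0 h |
| red | 0.37 M | 0.0111 M | 7.4 mM | 1.1 mM | 70 °C |  | 8.0 h |

| run | time / h | monomer in chains / % | side product / % |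
|---|---|---|---|
| alder | 0.833 | 0.6 | 0 |
| alder | 1.33 | 1.3 | 0.9 |
| alder | 2.00 | 2.6 | 0.2 |
| alder | 4.00 | 6.1 | 0 |
| alder | 6.00 | 9.7 | 0.2 |
| alder | 10.0 | 16.3 | 0.5 |
| oak | 0.417 | 1.7 | 0.6 |
| oak | 1.33 | 5.6 | 0.1 |
| oak | 2.00 | 9.4 | 1.5 |
| oak | 3.00 | 14.0 | 0 |
| oak | 5.00 | 19.3 | 1.4 |
| oak | 6.00 | 21.7 | 0.7 |
| cedar | 0.833 | 0.2 | 0.6 |
| cedar | 2.50 | 2.4 | 0.1 |
| cedar | 4.00 | 6.3 | 0 |
| cedar | 6.00 | 9.6 | 0.4 |
| cedar | 10.0 | 14.8 | 0.5 |

(scatter of a reading: 0.5 percentage points)

- the flask that comes out highest in share of monomer in chains in all that became monomer in chains or side product, or "all alike" when all lie within 1.5 percentage points (grey / red / all alike)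
- share of monomer in chains in all that became monomer in chains or side product, grey
- share of monomer in chains in all that became monomer in chains or side product, red

- in percentages every species weighs as the free monomer in it: one side product counts as two

I follow the loss ratio: side product per unit of monomer in chains, the inverse of a selectivity factor. The share asked for is one over one plus that ratio.

Single side readings are weak, with a scatter of 0.5 percentage points beside last readings of 0.5% in alder and 0.7% in oak, so I add the last two rows of each table and set column against column. Alder at 45 °C gives a loss ratio of 2.69%. Oak at 60 °C gives 5.12%. Both are rough readings, and those two runs differ also in impurity and in the times of these rows, which I set aside. As my own assumption, I freeze the ratio in time and let it move with temperature.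

1.90 is then the climb, the factor by which the loss ratio grows from alder's temperature to oak's. Applying the climb as a steady factor per degree, grey's ratio comes to 3.34% and red's to 7.86%. My shares are therefore 96.8% for grey and 92.7% for red, with grey the higher.

The forecast also names grey, with 96.7% for grey and 87% for red, a red below mine. One of its grounds for red is that “initiator is spent within hours, so polymer plateaus near 19%”.

The flask gives grey, with 98.4% for grey and 93.0% for red.

    free monomer + initiator → living end + monomer in chains (k = 8.00 /M/h, Ea = 75.0 kJ/mol)
    free monomer + living end → monomer in chains + living end, rate k2*[living end]*[free monomer] (k = 20.0 /M/h, Ea = 56.0 kJ/mol)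
    living end + transfer agent → dead chain (kL = 5.20 /M/h, Ea = 72.0 kJ/mol)
    free monomer + monomer in chains → side product (k = 0.0660 /M/h, Ea = 94.0 kJ/mol)
    2 free monomer → self-condensation product (k = 0.470 /M/h, Ea = 76.0 kJ/mol)
    initiator + impurity → spent initiator (k = 16000 /M/h, Ea = 67.0 kJ/mol)
    (constants at 70 °C)

At 8.00 h red has 0.0110% of its own initiator charge left, yet living end stands at 0.00425 M and monomer in chains at 29.9%, above the forecast's 19%. With side product at 2.25%, red's loss ratio is 7.53%. The largest single effect on the gap between red and grey is what temperature does to the side-product step: the gap of −5.3 points becomes 0.67 points without it. For the same flask as red run at 95 °C, the climb from oak gives a share of 81.3%, and that flask gives 79.8%.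

(Readings and results were generated by integration for substances that don't exist; the scatter is artificial.)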